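**Retrosynthetic overview**
1. The target is an acetylphloroglucinol ring B whose C3 and C5 carry, through CH2 bridges, two butanoyl-methylphloroglucinol monomethyl ether rings A and C; the last operation is hydrogenolysis of seven benzyl ethers.
2. The strategy rests on the three phenolic oxygens at C2, C4 and C6 of ring B, each ortho or para to the acetyl-bearing carbon C1: all three C–O bonds are made in one step by displacement of fluoride with benzyloxide on a 2,4,6-trifluoroacetophenone that already carries both arms.
3. The two aryl–CH2 bonds come from two successive Negishi couplings of benzylic zinc reagents with 3-bromo-5-iodo-2,4,6-trifluoroacetophenone, first at C–I and then at C–Br.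
4. Both arm chlorides come from 2,4,6-trihydroxytoluene through one C-butanoylation; the order of O-methylation and O-benzylation fixes where the methoxy group sits, and formylation, reduction and chlorination add the CH2Cl group.
5. No ring is formed in the route; rings A, B and C are bought as aromatic rings.

Key step: step 16

Remark on the structure: rings A and C are constitutional isomers. In ring A the methoxy group is para to the butanoyl group and the bridging CH2 lies between OMe and OH. In ring C the methoxy group is ortho to the butanoyl group and the bridging CH2 lies between two OH groups. The SNAr precursor therefore carries two different arms, which are attached one after the other. The target has no stereocenter.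

**Route**

Step 1
Reactants: 1 2,4,6-trihydroxytoluene; 2 butanoyl chloride
Product: 3 1-(2,4,6-trihydroxy-3-methylphenyl)butan-1-one
Conditions: AlCl3, PhNO2, 25 → 65 °C; aq. HCl work-up
Reagents that add atoms: none
Why: Friedel–Crafts C-acylation of the phloroglucinol nucleus, in which the two free ring positions of 1 are equivalent and the first acyl group slows a second acylation.

Step 2
Reactants: 3 1-(2,4,6-trihydroxy-3-methylphenyl)butan-1-one
Product: 4 1-(2,6-dihydroxy-4-methoxy-3-methylphenyl)butan-1-one (aspidinol)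
Conditions: Me2SO4 (1.0 equiv), K2CO3 (1.0 equiv), acetone, 0 → 25 °C
Reagents that add atoms: dimethyl sulfate COS(=O)(=O)OC
Why: Williamson O-methylation with one equivalent of base and electrophile should take the hydroxyl para to the ketone, which is the most acidic one and the only one not held in a hydrogen bond to the carbonyl.

Step 3
Reactants: 4 1-(2,6-dihydroxy-4-methoxy-3-methylphenyl)butan-1-one
Product: 5 1-[2,6-bis(benzyloxy)-4-methoxy-3-methylphenyl]butan-1-one
Conditions: BnBr (2.6 equiv), K2CO3, KI (cat.), DMF, 60 °C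
Reagents that add atoms: benzyl bromide BrCc1ccccc1
Why: Williamson etherification under forcing conditions in a dipolar aprotic solvent should benzylate both chelated ortho-hydroxyls on oxygen.

Step 4
Reactants: 5 1-[2,6-bis(benzyloxy)-4-methoxy-3-methylphenyl]butan-1-one
Product: 7 2,4-bis(benzyloxy)-3-butanoyl-6-methoxy-5-methylbenzaldehyde, via aryl iminium salt 6 (not isolated)
Conditions: POCl3, DMF, 0 → 60 °C; then H2O, 25 °C
Reagents that add atoms: N,N-dimethylformamide CN(C)C=O; water O
Why: Vilsmeier–Haack formylation at the only free ring position, which is ortho to two alkoxy groups and para to the third, while the ketone is twisted between two benzyloxy groups and is slow to enolise.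

Step 5
Reactants: 7 2,4-bis(benzyloxy)-3-butanoyl-6-methoxy-5-methylbenzaldehyde
Product: 8 1-[2,6-bis(benzyloxy)-3-(hydroxymethyl)-4-methoxy-5-methylphenyl]butan-1-one
Conditions: NaBH4 (0.6 equiv), THF/MeOH, −15 °C
Reagents that add atoms: none
Why: Chemoselective borohydride reduction, since the aldehyde is far more electrophilic than the doubly ortho-substituted aryl ketone at low temperature.

Step 6
Reactants: 8 1-[2,6-bis(benzyloxy)-3-(hydroxymethyl)-4-methoxy-5-methylphenyl]butan-1-one
Product: 9 1-[2,6-bis(benzyloxy)-3-(chloromethyl)-4-methoxy-5-methylphenyl]butan-1-one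
Conditions: SOCl2 (1.2 equiv), CH2Cl2, 0 °C; crude used at once
Reagents that add atoms: thionyl chloride ClS(Cl)=O
Why: Deoxychlorination of an electron-rich benzylic alcohol through its chlorosulfite; the ring is fully substituted, so the reactive chloride cannot alkylate another molecule on carbon.

Step 7
Reactants: 3 1-(2,4,6-trihydroxy-3-methylphenyl)butan-1-one
Product: 10 1-[4,6-bis(benzyloxy)-2-hydroxy-3-methylphenyl]butan-1-one
Conditions: BnBr (2.05 equiv), K2CO3 (2.2 equiv), acetone, 25 → 50 °C
Reagents that add atoms: benzyl bromide BrCc1ccccc1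
Why: Williamson etherification in order of phenol reactivity: the para-hydroxyl reacts first, then the ortho-hydroxyl next to the ring hydrogen, and the ortho-hydroxyl wedged between the C-methyl and the butanoyl group, the most hindered and most strongly chelated, should remain free.

Step 8
Reactants: 10 1-[4,6-bis(benzyloxy)-2-hydroxy-3-methylphenyl]butan-1-one
Product: 11 1-[4,6-bis(benzyloxy)-2-methoxy-3-methylphenyl]butan-1-one
Conditions: MeI (3 equiv), K2CO3, DMF, 50 °C
Reagents that add atoms: iodomethane CI
Why: Williamson O-methylation of the last, chelated phenol with a small electrophile in excess.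

Step 9
Reactants: 11 1-[4,6-bis(benzyloxy)-2-methoxy-3-methylphenyl]butan-1-one
Product: 13 2,6-bis(benzyloxy)-3-butanoyl-4-methoxy-5-methylbenzaldehyde, via aryl iminium salt 12 (not isolated)
Conditions: POCl3, DMF, 0 → 60 °C; then H2O, 25 °C
Reagents that add atoms: N,N-dimethylformamide CN(C)C=O; water O
Why: Vilsmeier–Haack formylation at the only free ring position, which lies between two benzyloxy groups and para to the methoxy group.

Step 10
Reactants: 13 2,6-bis(benzyloxy)-3-butanoyl-4-methoxy-5-methylbenzaldehyde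
Product: 14 1-[2,4-bis(benzyloxy)-3-(hydroxymethyl)-6-methoxy-5-methylphenyl]butan-1-one
Conditions: NaBH4 (0.6 equiv), THF/MeOH, −15 °C
Reagents that add atoms: none
Why: Chemoselective borohydride reduction of the aldehyde beside the hindered, twisted aryl ketone.

Step 11
Reactants: 14 1-[2,4-bis(benzyloxy)-3-(hydroxymethyl)-6-methoxy-5-methylphenyl]butan-1-one
Product: 15 1-[2,4-bis(benzyloxy)-3-(chloromethyl)-6-methoxy-5-methylphenyl]butan-1-one
Conditions: SOCl2 (1.2 equiv), CH2Cl2, 0 °C; crude used at once
Reagents that add atoms: thionyl chloride ClS(Cl)=O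
Why: Deoxychlorination of the electron-rich benzylic alcohol through its chlorosulfite, as in step 6.

Step 12
Reactants: 16 1-(2,4,6-trifluorophenyl)ethanone
Product: 17 1-(3-bromo-2,4,6-trifluorophenyl)ethanone
Conditions: NBS (1.05 equiv), conc. H2SO4, 25 → 50 °C
Reagents that add atoms: N-bromosuccinimide O=C1CCC(=O)N1Br
Why: Electrophilic aromatic bromination of a deactivated arene by acid-activated NBS: C3 and C5 are equivalent, each ortho to two fluorines, para to the third and meta to the acetyl group, the first bromine slows a second substitution, and the ketone, fully protonated in concentrated acid, enolises too slowly for side-chain bromination to compete.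

Step 13
Reactants: 17 1-(3-bromo-2,4,6-trifluorophenyl)ethanone
Product: 18 1-(3-bromo-2,4,6-trifluoro-5-iodophenyl)ethanone
Conditions: NIS (1.2 equiv), CF3SO3H, 0 → 25 °C
Reagents that add atoms: N-iodosuccinimide O=C1CCC(=O)N1I
Why: Electrophilic aromatic iodination of a deactivated arene by NIS in triflic acid at the one remaining ring position, on which the directing effects of the three fluorines and the acetyl group agree.

Step 14
Reactants: 9 1-[2,6-bis(benzyloxy)-3-(chloromethyl)-4-methoxy-5-methylphenyl]butan-1-one; 18 1-(3-bromo-2,4,6-trifluoro-5-iodophenyl)ethanone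
Product: 20 1-(3-bromo-2,4,6-trifluoro-5-{[2,4-bis(benzyloxy)-3-butanoyl-6-methoxy-5-methylphenyl]methyl}phenyl)ethanone, via benzylic zinc chloride 19 (not isolated)
Conditions: 9 (1.1 equiv), Zn dust, LiCl, THF, 25 °C; then 18, Pd(PPh3)4 (3 mol %), THF, 0 → 25 °C
Reagents that add atoms: none
Why: LiCl-assisted zinc insertion gives a benzylic zinc chloride that tolerates ketones, and in the Negishi coupling zerovalent palladium should insert into C–I much faster than into C–Br at or below room temperature.

Step 15
Reactants: 15 1-[2,4-bis(benzyloxy)-3-(chloromethyl)-6-methoxy-5-methylphenyl]butan-1-one; 20 the bromide from step 14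
Product: 22 1-(2,4,6-trifluoro-3-{[2,4-bis(benzyloxy)-3-butanoyl-6-methoxy-5-methylphenyl]methyl}-5-{[2,6-bis(benzyloxy)-3-butanoyl-4-methoxy-5-methylphenyl]methyl}phenyl)ethanone, via benzylic zinc chloride 21 (not isolated)
Conditions: 15 (1.5 equiv), Zn dust, LiCl, THF, 25 °C; then 20, Pd(OAc)2 (4 mol %), SPhos (8 mol %), THF, 50 °C
Reagents that add atoms: none
Why: Negishi coupling at the remaining C–Br bond, which is activated by its two ortho fluorines, with a more active biarylphosphine catalyst and mild heating.

Step 16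
Reactants: 22 the trifluoro ketone from step 15; 23 benzyl alcohol
Product: 25 1-(2,4,6-tris(benzyloxy)-3-{[2,4-bis(benzyloxy)-3-butanoyl-6-methoxy-5-methylphenyl]methyl}-5-{[2,6-bis(benzyloxy)-3-butanoyl-4-methoxy-5-methylphenyl]methyl}phenyl)ethanone, via sodium benzyloxide 24 (not isolated)
Conditions: 23 (12 equiv), NaH (8 equiv), THF, 0 → 25 °C until H2 evolution ends; then 22, DMSO, 25 → 75 °C; three equivalents of the benzyloxide are taken up, one per C–F bond
Reagents that add atoms: benzyl alcohol OCc1ccccc1
Why: Benzyloxide adds in turn to C2, C4 and C6 of ring B to give Meisenheimer anions whose charge lies on C1, C3 and C5 and is delocalised from C1 into the acetyl carbonyl, and fluoride, the best leaving group when addition is rate-limiting, then departs, so that three equivalents of the alkoxide end up in the product as its three new aryl C–O bonds. The closest known reaction type is the alkoxy-defluorination of 2- and 4-fluoroaryl ketones and of polyfluorinated benzonitriles by SNAr. No ring is closed and no stereocenter is formed. The step needs chemoselectivity for the three C–F carbons over addition or aldol chemistry at the three ketones, and this should be secured because each carbonyl is flanked by two ortho substituents that twist and shield it. An excess of benzyl alcohol over NaH keeps enolisation of the acetyl group reversible, so the reactive keto form stays available. Each benzyloxy group that has entered sits meta to the remaining C–F carbons, on a ring carbon that carries none of the Meisenheimer charge, so it acts mainly through its inductive pull and should not shut down the later exchanges, and both arms are meta to the acetyl group and leave the small fluorides open to attack perpendicular to the ring.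

Step 17
Reactants: 25 the hepta-O-benzyl ether from step 16
Product: 26 1-(2,4,6-trihydroxy-3-{[3-butanoyl-2,4-dihydroxy-6-methoxy-5-methylphenyl]methyl}-5-{[3-butanoyl-2,6-dihydroxy-4-methoxy-5-methylphenyl]methyl}phenyl)ethanone (CNP0184345.0)
Conditions: H2 (1 atm), 10% Pd/C, EtOAc/MeOH, 25 °C
Reagents that add atoms: none
Why: Heterogeneous hydrogenolysis of the seven benzyl aryl ethers under neutral conditions, which should leave the chelated aryl ketones, the methyl ethers and the diarylmethane bridges untouched.

**Compound list**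
1 | 2,4,6-trihydroxytoluene | Cc1c(O)cc(O)cc1O | starting material
2 | butanoyl chloride | CCCC(Cl)=O | starting material
3 | 1-(2,4,6-trihydroxy-3-methylphenyl)butan-1-one | CCCC(=O)c1c(O)cc(O)c(C)c1O | intermediate
4 | 1-(2,6-dihydroxy-4-methoxy-3-methylphenyl)butan-1-one (aspidinol) | CCCC(=O)c1c(O)cc(OC)c(C)c1O | intermediate
5 | 1-[2,6-bis(benzyloxy)-4-methoxy-3-methylphenyl]butan-1-one | CCCC(=O)c1c(OCc2ccccc2)cc(OC)c(C)c1OCc1ccccc1 | intermediate
6 | N-{[2,4-bis(benzyloxy)-3-butanoyl-6-methoxy-5-methylphenyl]methylidene}-N-methylmethanaminium dichlorophosphate (not isolated) | CCCC(=O)c1c(OCc2ccccc2)c(C=[N+](C)C)c(OC)c(C)c1OCc1ccccc1.[O-]P(=O)(Cl)Cl | intermediate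
7 | 2,4-bis(benzyloxy)-3-butanoyl-6-methoxy-5-methylbenzaldehyde | CCCC(=O)c1c(OCc2ccccc2)c(C=O)c(OC)c(C)c1OCc1ccccc1 | intermediate
8 | 1-[2,6-bis(benzyloxy)-3-(hydroxymethyl)-4-methoxy-5-methylphenyl]butan-1-one | CCCC(=O)c1c(OCc2ccccc2)c(CO)c(OC)c(C)c1OCc1ccccc1 | intermediate
9 | 1-[2,6-bis(benzyloxy)-3-(chloromethyl)-4-methoxy-5-methylphenyl]butan-1-one | CCCC(=O)c1c(OCc2ccccc2)c(CCl)c(OC)c(C)c1OCc1ccccc1 | intermediate
10 | 1-[4,6-bis(benzyloxy)-2-hydroxy-3-methylphenyl]butan-1-one | CCCC(=O)c1c(OCc2ccccc2)cc(OCc2ccccc2)c(C)c1O | intermediate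
11 | 1-[4,6-bis(benzyloxy)-2-methoxy-3-methylphenyl]butan-1-one | CCCC(=O)c1c(OCc2ccccc2)cc(OCc2ccccc2)c(C)c1OC | intermediate
12 | N-{[2,6-bis(benzyloxy)-3-butanoyl-4-methoxy-5-methylphenyl]methylidene}-N-methylmethanaminium dichlorophosphate (not isolated) | CCCC(=O)c1c(OCc2ccccc2)c(C=[N+](C)C)c(OCc2ccccc2)c(C)c1OC.[O-]P(=O)(Cl)Cl | intermediate
13 | 2,6-bis(benzyloxy)-3-butanoyl-4-methoxy-5-methylbenzaldehyde | CCCC(=O)c1c(OCc2ccccc2)c(C=O)c(OCc2ccccc2)c(C)c1OC | intermediate
14 | 1-[2,4-bis(benzyloxy)-3-(hydroxymethyl)-6-methoxy-5-methylphenyl]butan-1-one | CCCC(=O)c1c(OCc2ccccc2)c(CO)c(OCc2ccccc2)c(C)c1OC | intermediate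
15 | 1-[2,4-bis(benzyloxy)-3-(chloromethyl)-6-methoxy-5-methylphenyl]butan-1-one | CCCC(=O)c1c(OCc2ccccc2)c(CCl)c(OCc2ccccc2)c(C)c1OC | intermediate
16 | 1-(2,4,6-trifluorophenyl)ethanone | CC(=O)c1c(F)cc(F)cc1F | starting material
17 | 1-(3-bromo-2,4,6-trifluorophenyl)ethanone | CC(=O)c1c(F)cc(F)c(Br)c1F | intermediate
18 | 1-(3-bromo-2,4,6-trifluoro-5-iodophenyl)ethanone | CC(=O)c1c(F)c(I)c(F)c(Br)c1F | intermediate
19 | {[2,4-bis(benzyloxy)-3-butanoyl-6-methoxy-5-methylphenyl]methyl}zinc chloride (not isolated) | CCCC(=O)c1c(OCc2ccccc2)c(C[Zn]Cl)c(OC)c(C)c1OCc1ccccc1 | intermediate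
20 | 1-(3-bromo-2,4,6-trifluoro-5-{[2,4-bis(benzyloxy)-3-butanoyl-6-methoxy-5-methylphenyl]methyl}phenyl)ethanone | CC(=O)c1c(F)c(Cc2c(OCc3ccccc3)c(C(=O)CCC)c(OCc3ccccc3)c(C)c2OC)c(F)c(Br)c1F | intermediate
21 | {[2,6-bis(benzyloxy)-3-butanoyl-4-methoxy-5-methylphenyl]methyl}zinc chloride (not isolated) | CCCC(=O)c1c(OCc2ccccc2)c(C[Zn]Cl)c(OCc2ccccc2)c(C)c1OC | intermediate
22 | 1-(2,4,6-trifluoro-3-{[2,4-bis(benzyloxy)-3-butanoyl-6-methoxy-5-methylphenyl]methyl}-5-{[2,6-bis(benzyloxy)-3-butanoyl-4-methoxy-5-methylphenyl]methyl}phenyl)ethanone | CC(=O)c1c(F)c(Cc2c(OCc3ccccc3)c(C(=O)CCC)c(OCc3ccccc3)c(C)c2OC)c(F)c(Cc2c(OCc3ccccc3)c(C)c(OC)c(C(=O)CCC)c2OCc2ccccc2)c1F | intermediate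
23 | benzyl alcohol | OCc1ccccc1 | starting material
24 | sodium benzyloxide (not isolated) | [Na+].[O-]Cc1ccccc1 | intermediate
25 | 1-(2,4,6-tris(benzyloxy)-3-{[2,4-bis(benzyloxy)-3-butanoyl-6-methoxy-5-methylphenyl]methyl}-5-{[2,6-bis(benzyloxy)-3-butanoyl-4-methoxy-5-methylphenyl]methyl}phenyl)ethanone | CC(=O)c1c(OCc2ccccc2)c(Cc2c(OCc3ccccc3)c(C(=O)CCC)c(OCc3ccccc3)c(C)c2OC)c(OCc2ccccc2)c(Cc2c(OCc3ccccc3)c(C)c(OC)c(C(=O)CCC)c2OCc2ccccc2)c1OCc1ccccc1 | intermediate
26 | 1-(2,4,6-trihydroxy-3-{[3-butanoyl-2,4-dihydroxy-6-methoxy-5-methylphenyl]methyl}-5-{[3-butanoyl-2,6-dihydroxy-4-methoxy-5-methylphenyl]methyl}phenyl)ethanone (CNP0184345.0) | CCCC(=O)c1c(O)c(C)c(OC)c(Cc2c(O)c(Cc3c(O)c(C)c(OC)c(C(=O)CCC)c3O)c(O)c(C(C)=O)c2O)c1O | target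

**Step count**
Total: 17 steps. Longest linear sequence: 10 steps (1, 2, 3, 4, 5, 6, 14, 15, 16, 17).

**Steps most likely to fail**

Step 16. The exchange may stall after one or two fluorides, because each new ortho benzyloxy group turns the acetyl group further out of the ring plane and part of the ketone rests as its enolate; at the higher temperature then needed the ketones may begin to condense. The fallback brings the three oxygens of ring B in from the start and sets out from chlorides 9 and 15. Commercial 2,4,6-trihydroxyacetophenone would be perbenzylated (BnBr, K2CO3, DMF) to 1-[2,4,6-tris(benzyloxy)phenyl]ethanone F1, brominated once (NBS, MeCN, 0 °C) to 1-[2,4,6-tris(benzyloxy)-3-bromophenyl]ethanone F2 and iodinated (NIS, CF3CO2H cat., MeCN) to 1-[2,4,6-tris(benzyloxy)-3-bromo-5-iodophenyl]ethanone F3. Negishi coupling of F3 with zinc reagent 19 from 9 at C–I (Pd(OAc)2, SPhos, THF, 25 °C) should give 1-(2,4,6-tris(benzyloxy)-3-bromo-5-{[2,4-bis(benzyloxy)-3-butanoyl-6-methoxy-5-methylphenyl]methyl}phenyl)ethanone F4. A second Negishi coupling of F4 with zinc reagent 21 from 15 at C–Br (same catalyst, 60 °C) comes back to the route at 25.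

Step 7. The two chelated ortho-hydroxyls may not be told apart well enough, so that the regioisomeric dibenzyl ether and the tribenzyl ether form alongside 10. The fallback fixes the methoxy position through a para relationship to a formyl group; it sets out from 1. Vilsmeier–Haack formylation (POCl3, DMF, EtOAc, 25 °C; then H2O) would give 2,4,6-trihydroxy-3-methylbenzaldehyde F5. Methylation of the hydroxyl para to the formyl group (Me2SO4 1 equiv, K2CO3, acetone) would give 2,6-dihydroxy-4-methoxy-3-methylbenzaldehyde F6. Friedel–Crafts acylation with 2 (TiCl4, CH2Cl2, 0 → 25 °C) at the only free ring position would give 3-butanoyl-2,6-dihydroxy-4-methoxy-5-methylbenzaldehyde F7. Dibenzylation (BnBr, K2CO3, DMF, 60 °C) comes back to the route at 13, so that steps 7 to 9 are not needed.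

Step 14. The electron-rich benzylic chloride 9 may ionise or couple with itself during zinc insertion, and the catalyst may begin to insert into C–Br before all C–I is consumed. The fallback joins the fragments at the aldehyde oxidation level and sets out from aldehyde 7 and iodide 18. A Nozaki–Hiyama–Kishi coupling (CrCl2, NiCl2 cat., DMF, 25 °C), which is selective for the aldehyde over the ketones and for C–I over C–Br, would give the racemic carbinol 1-(3-bromo-2,4,6-trifluoro-5-{[2,4-bis(benzyloxy)-3-butanoyl-6-methoxy-5-methylphenyl](hydroxy)methyl}phenyl)ethanone F8. Ionic hydrogenation of the carbinol, which ionises readily next to the trialkoxyaryl ring (Et3SiH, CF3CO2H, CH2Cl2, 0 °C), removes the carbinol stereocenter and comes back to the route at 20.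

**Further compounds**
F1 | step 16 | 1-[2,4,6-tris(benzyloxy)phenyl]ethanone | CC(=O)c1c(OCc2ccccc2)cc(OCc2ccccc2)cc1OCc1ccccc1
F2 | step 16 | 1-[2,4,6-tris(benzyloxy)-3-bromophenyl]ethanone | CC(=O)c1c(OCc2ccccc2)cc(OCc2ccccc2)c(Br)c1OCc1ccccc1
F3 | step 16 | 1-[2,4,6-tris(benzyloxy)-3-bromo-5-iodophenyl]ethanone | CC(=O)c1c(OCc2ccccc2)c(I)c(OCc2ccccc2)c(Br)c1OCc1ccccc1
F4 | step 16 | 1-(2,4,6-tris(benzyloxy)-3-bromo-5-{[2,4-bis(benzyloxy)-3-butanoyl-6-methoxy-5-methylphenyl]methyl}phenyl)ethanone | CC(=O)c1c(OCc2ccccc2)c(Cc2c(OCc3ccccc3)c(C(=O)CCC)c(OCc3ccccc3)c(C)c2OC)c(OCc2ccccc2)c(Br)c1OCc1ccccc1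
F5 | step 7 | 2,4,6-trihydroxy-3-methylbenzaldehyde | Cc1c(O)cc(O)c(C=O)c1O
F6 | step 7 | 2,6-dihydroxy-4-methoxy-3-methylbenzaldehyde | Cc1c(OC)cc(O)c(C=O)c1O
F7 | step 7 | 3-butanoyl-2,6-dihydroxy-4-methoxy-5-methylbenzaldehyde | CCCC(=O)c1c(OC)c(C)c(O)c(C=O)c1O
F8 | step 14 | 1-(3-bromo-2,4,6-trifluoro-5-{[2,4-bis(benzyloxy)-3-butanoyl-6-methoxy-5-methylphenyl](hydroxy)methyl}phenyl)ethanone (racemic) | CC(=O)c1c(F)c(C(O)c2c(OCc3ccccc3)c(C(=O)CCC)c(OCc3ccccc3)c(C)c2OC)c(F)c(Br)c1F
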